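The route rests on closing the ten-membered carbocycle at the bond it shares with the butenolide, C7–C8 (the lactone β- and γ-carbons at the ring fusion). An open-chain (Z)-β-triflyloxy enoate (C7) carrying a trans-2,3-epoxy aldehyde (C8, with a C9–C10 epoxide) undergoes an intramolecular Nozaki–Hiyama–Kishi addition. The new C8 alkoxide lactonises onto the cis ester, so one operation forms the carbocycle and the butenolide. The step exploits the γ-ylidene butenolide: base then opens the epoxide from C8, which gives the C8=C9 enol double bond and the C10 tertiary alcohol. C10 is set by a Sharpless epoxidation, C2 by a vinylogous aldol reaction, and C6 comes from (S)-malic acid.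

Key step: step 18

Locants used for all compounds (germacrane numbering): carbocycle C1–C10 with C10 the methyl carbinol carbon (methyl = C14), C2 the acetoxy carbon, C3=C4, C15 the CH2O group on C4, C6 the angeloyloxy carbon, C7 and C8 the ring-fusion carbons; lactone C11 (α-carbon), C12 (C=O), C13 (CH2OAc).

Assumption: the (S,S)-antipode of the bisphosphoramide catalyst in step 3 is taken to direct Si-face addition to aldehyde 2 (giving 2S); if the sense is the opposite, the (R,R)-antipode is used.

Step 1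
Reactants: 1 tert-butyl(diphenyl)(prop-2-yn-1-yloxy)silane
Product: 2 4-(tert-butyldiphenylsilyloxy)but-2-ynal
Conditions: n-BuLi, THF, −78 °C; DMF; aq. KH2PO4
Reagents that add atoms: N,N-dimethylformamide CN(C)C=O
Why: Formylation of the lithium acetylide with DMF, with a phosphate quench that should release the ynal (C2, C3, C4, C15) without conjugate addition of the amine.

Step 2
Reactants: 3 methyl 3-methylbut-2-enoate
Product: 4 1-methoxy-1-(tert-butyldimethylsilyloxy)-3-methylbuta-1,3-diene
Conditions: LiN(iPr)2, THF, DMPU, −78 °C; TBSCl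
Reagents that add atoms: tert-butyldimethylsilyl chloride CC(C)(C)[Si](C)(C)Cl
Why: γ-Deprotonation to the extended enolate and O-silylation (silyl ketene acetal formation) should give the dienolate that supplies C8, C9, C10, C14 and C1.

Step 3
Reactants: 2 4-(tert-butyldiphenylsilyloxy)but-2-ynal; 4 silyl dienolate
Product: 5 methyl (2E,5S)-8-(tert-butyldiphenylsilyloxy)-5-hydroxy-3-methyloct-2-en-6-ynoate
Conditions: SiCl4, (S,S)-bisphosphoramide [pentane-1,5-diyl-bridged bis-phosphoramide of N,N'-dimethyl-1,1'-binaphthyl-2,2'-diamine] (5 mol%), iPr2NEt (cat.), CH2Cl2, −78 °C; aq. NaHCO3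
Reagents that add atoms: none
Why: Lewis-base-activated SiCl4 vinylogous Mukaiyama aldol reaction, in which the dienolate should react at its γ-carbon through an open s-trans transition state (hence 9E) while the chiral phosphoramide-bound silicon cation exposes the Si face of the ynal and sets C2 as S.

Step 4
Reactants: 5 methyl (2E,5S)-8-(tert-butyldiphenylsilyloxy)-5-hydroxy-3-methyloct-2-en-6-ynoate
Product: 6 (2E,5S,6Z)-8-(tert-butyldiphenylsilyloxy)-7-iodo-3-methylocta-2,6-diene-1,5-diol
Conditions: NaAlH2(OCH2CH2OMe)2, THF, 0 °C to rt; I2, −78 °C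
Reagents that add atoms: iodine II
Why: Alkoxide-directed trans-hydroalumination of the propargylic alcohol (hydride to C3, aluminium to C4) and iodinolysis with retention should give the Z-alkenyl iodide with iodine cis to C2, while the ester is reduced to the C8 allylic alcohol.

Step 5
Reactants: 6 (2E,5S,6Z)-8-(tert-butyldiphenylsilyloxy)-7-iodo-3-methylocta-2,6-diene-1,5-diol
Product: 8 alkenyl iodide bearing 8-OTBS 2-OTES 15-OTBDPS, via mono-TBS ether 7 (not isolated)
Conditions: TBSCl (1.05 equiv), imidazole, DMF, −20 °C; then TESCl, 0 °C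
Reagents that add atoms: tert-butyldimethylsilyl chloride CC(C)(C)[Si](C)(C)Cl; chlorotriethylsilane CC[Si](Cl)(CC)CC
Why: Sequential silyl ether formation in which the primary allylic C8 alcohol should react first with the bulky TBSCl and the secondary C2 alcohol then with TESCl, giving three silyl ethers of graded lability.

Step 6
Reactants: 9 (S)-2-(2,2-dimethyl-5-oxo-1,3-dioxolan-4-yl)acetic acid
Product: 10 1,3-dioxoisoindolin-2-yl (S)-2-(2,2-dimethyl-5-oxo-1,3-dioxolan-4-yl)acetate
Conditions: N-hydroxyphthalimide, N,N'-diisopropylcarbodiimide, DMAP (cat.), CH2Cl2, rt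
Reagents that add atoms: N-hydroxyphthalimide ON1C(=O)c2ccccc2C1=O
Why: Carbodiimide esterification should give the redox-active ester of the malic acid acetonide, which carries C5, C6 (S) and C7.

Step 7
Reactants: 8 alkenyl iodide; 10 redox-active ester
Product: 11 (6S)-dioxolanone with the C4–C5 bond formed
Conditions: NiBr2(MeOCH2CH2OMe) (10 mol%), 4,4'-di-tert-butyl-2,2'-bipyridine, Zn, DMA, rt
Reagents that add atoms: none
Why: Nickel-catalysed decarboxylative cross-electrophile coupling, in which the primary C5 radical from reductive fragmentation of the ester should be captured by the alkenylnickel species with retention of olefin geometry (C2 and C5 cis), leaving C6 untouched.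

Step 8
Reactants: 11 (6S)-dioxolanone
Product: 12 α-hydroxy N-methoxy-N-methylamide (6-OH, C7 amide)
Conditions: MeNHOMe·HCl, iPrMgCl (amide preformed), THF, −20 °C
Reagents that add atoms: N,O-dimethylhydroxylamine hydrochloride CNOC.Cl
Why: Aminolysis of the activated dioxolanone by the magnesium amide should open the acetonide with loss of acetone and free the C6 hydroxyl.

Step 9
Reactants: 12 α-hydroxy N-methoxy-N-methylamide
Product: 13 6-O-angeloyl N-methoxy-N-methylamide
Conditions: angelic acid, 2,4,6-trichlorobenzoyl chloride, Et3N, toluene, rt; then 12, 80 °C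
Reagents that add atoms: angelic acid C/C=C(/C)C(=O)O
Why: Yamaguchi-type mixed-anhydride esterification run without a nucleophilic catalyst should acylate the hindered C6 alcohol without Z-to-E isomerisation of the angeloyl group.

Step 10
Reactants: 14 methyl 3-hydroxypropanoate
Product: 15 methyl 3-(triethylsilyloxy)propanoate
Conditions: TESCl, imidazole, CH2Cl2, 0 °C
Reagents that add atoms: chlorotriethylsilane CC[Si](Cl)(CC)CC
Why: Silyl ether formation should give the C11–C12–C13 unit with C13–O masked by the same labile group as C2–O.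

Step 11
Reactants: 13 6-O-angeloyl N-methoxy-N-methylamide; 15 methyl 3-(triethylsilyloxy)propanoate
Product: 16 β-keto ester (C7 ketone, C11 epimers)
Conditions: LiN(iPr)2, 15, THF, −78 °C; then 13; AcOH quench at −78 °C
Reagents that add atoms: none
Why: Crossed Claisen-type acylation of the lithium ester enolate by the N-methoxy-N-methylamide, whose chelated tetrahedral adduct should collapse only on work-up; C11 forms as an epimer mixture that step 12 makes trigonal.

Step 12
Reactants: 16 β-keto ester
Product: 17 (Z)-enol triflate (7-OTf cis to the C12 ester)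
Conditions: LiN(SiMe3)2, THF, −78 °C; N-(5-chloro-2-pyridyl)bis(trifluoromethanesulfonimide), −78 to −40 °C
Reagents that add atoms: N-(5-chloro-2-pyridyl)bis(trifluoromethanesulfonimide) O=S(=O)(N(c1ccc(Cl)cn1)S(=O)(=O)C(F)(F)F)C(F)(F)F
Why: Chelation-controlled enol triflate formation, in which O-sulfonylation of the lithium-chelated Z enolate on the ketone oxygen should place the triflate cis to the ester and C6 cis to C13.

Step 13
Reactants: 17 (Z)-enol triflate
Product: 18 2,13-diol
Conditions: PPTS, MeOH/CH2Cl2, 0 °C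
Reagents that add atoms: none
Why: Acid-catalysed methanolysis (selective desilylation) should cleave the two triethylsilyl ethers much faster than the TBS and TBDPS ethers.

Step 14
Reactants: 18 2,13-diol
Product: 19 2,13-diacetate
Conditions: Ac2O, pyridine, DMAP (cat.), CH2Cl2, 0 °C
Reagents that add atoms: acetic anhydride CC(=O)OC(C)=O
Why: Acetylation of the only two free hydroxyls should install both acetates of the target in one operation.

Step 15
Reactants: 19 2,13-diacetate
Product: 20 C8 allylic alcohol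
Conditions: HF·pyridine, pyridine, THF, 0 °C
Reagents that add atoms: none
Why: Buffered HF (selective desilylation) should cleave the primary TBS ether while the more robust TBDPS ether, the esters and the enol triflate survive.

Step 16
Reactants: 20 C8 allylic alcohol
Product: 21 (9R,10R)-epoxy alcohol
Conditions: Ti(OiPr)4 (10 mol%), D-(−)-diethyl tartrate, t-BuOOH, 4 Å MS, CH2Cl2, −20 °C
Reagents that add atoms: tert-butyl hydroperoxide CC(C)(C)OO
Why: Sharpless asymmetric epoxidation of the only free allylic alcohol, where D-(−)-tartrate should deliver oxygen to the face of the 9E olefin that gives the (9R,10R)-epoxide and so fixes C10.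

Step 17
Reactants: 21 (9R,10R)-epoxy alcohol
Product: 22 epoxy aldehyde (C8 aldehyde, C7 enol triflate)
Conditions: Dess–Martin periodinane, NaHCO3, CH2Cl2, 0 °C
Reagents that add atoms: none
Why: Buffered Dess–Martin oxidation should give the sensitive α,β-epoxy aldehyde without epimerisation at C9; it is used at once.

Step 18
Reactants: 22 epoxy aldehyde
Product: 24 macrocyclic butenolide epoxide (C8 epimers), via ring-closed hydroxy ester 23 (not isolated)
Conditions: CrCl2 (8 equiv), NiCl2 (2 mol%), DMSO/THF, rt, 2 mM by slow addition; aq. NH4Cl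
Reagents that add atoms: none
Why: Zerovalent nickel (from NiCl2 and CrCl2) should insert into the activated C7–OTf bond, pass the alkenyl group to trivalent chromium with retention of the Z geometry, and the alkenylchromium then adds to the C8 aldehyde. The closest known reaction type is the Nozaki–Hiyama–Kishi coupling of (Z)-β-halo or β-triflyloxy enoates with aldehydes, which gives butenolides directly. The carbocycle closes by a 10-exo-trig carbonyl addition and the butenolide by a 5-exo-trig acyl substitution of the C8 alkoxide on the cis methyl ester. The one new stereocentre, C8, is not controlled and need not be, because step 19 makes it trigonal. The step needs insertion into the vinylogous acyl triflate in preference to the allylic esters, ring closure in preference to oligomerisation (high dilution), and lactonisation, which the Z geometry from step 12 secures.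

Step 19
Reactants: 24 macrocyclic butenolide epoxide
Product: 25 15-O-TBDPS ether of the target
Conditions: DBU, Bu4NOAc (buffer), THF, −20 to 0 °C
Reagents that add atoms: none
Why: E1cB-type vinylogous elimination, in which deprotonation of the acidic butenolide γ-hydrogen at C8 and opening of the adjacent epoxide should give the C8=C9 enol double bond and the C10 alcohol with C10 unchanged, the ten-membered ring holding C10 cis to C7 and the acetate buffer returning any C13 acetate lost from the dienolate.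

Step 20
Reactants: 25 15-O-TBDPS ether of the target
Product: 26 target CNP0165707.1
Conditions: HF·pyridine, pyridine, THF, 0 °C to rt
Reagents that add atoms: none
Why: Buffered, non-basic fluoride cleavage of the primary TBDPS ether (desilylation) should spare the three esters, the enol lactone and the tertiary allylic alcohol.

Compound list
1 | tert-butyl(diphenyl)(prop-2-yn-1-yloxy)silane | C#CCO[Si](c1ccccc1)(c1ccccc1)C(C)(C)C | starting material
2 | 4-(tert-butyldiphenylsilyloxy)but-2-ynal | O=CC#CCO[Si](c1ccccc1)(c1ccccc1)C(C)(C)C | intermediate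
3 | methyl 3-methylbut-2-enoate | COC(=O)C=C(C)C | starting material
4 | 1-methoxy-1-(tert-butyldimethylsilyloxy)-3-methylbuta-1,3-diene (ketene acetal geometry not defined) | COC(O[Si](C)(C)C(C)(C)C)=CC(C)=C | intermediate
5 | methyl (2E,5S)-8-(tert-butyldiphenylsilyloxy)-5-hydroxy-3-methyloct-2-en-6-ynoate | COC(=O)/C=C(\C)C[C@H](O)C#CCO[Si](c1ccccc1)(c1ccccc1)C(C)(C)C | intermediate
6 | (2E,5S,6Z)-8-(tert-butyldiphenylsilyloxy)-7-iodo-3-methylocta-2,6-diene-1,5-diol | OC/C=C(\C)C[C@H](O)/C=C(\I)CO[Si](c1ccccc1)(c1ccccc1)C(C)(C)C | intermediate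
7 | mono-TBS ether of 6 (8-OTBS, 2-OH; 2S, 9E, 3Z) | CC(C)(C)[Si](C)(C)OC/C=C(\C)C[C@H](O)/C=C(\I)CO[Si](c1ccccc1)(c1ccccc1)C(C)(C)C | intermediate
8 | alkenyl iodide (2S, 9E, 3Z; 8-OTBS, 2-OTES, 15-OTBDPS, 4-iodo) | CC(C)(C)[Si](C)(C)OC/C=C(\C)C[C@H](O[Si](CC)(CC)CC)/C=C(\I)CO[Si](c1ccccc1)(c1ccccc1)C(C)(C)C | intermediate
9 | (S)-2-(2,2-dimethyl-5-oxo-1,3-dioxolan-4-yl)acetic acid | CC1(C)OC(=O)[C@H](CC(=O)O)O1 | starting material
10 | 1,3-dioxoisoindolin-2-yl (S)-2-(2,2-dimethyl-5-oxo-1,3-dioxolan-4-yl)acetate | CC1(C)OC(=O)[C@H](CC(=O)ON2C(=O)c3ccccc3C2=O)O1 | intermediate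
11 | dioxolanone (2S,6S; 3E with C2 and C5 cis, 9E; C6–O and C7 as 2,2-dimethyl-1,3-dioxolan-4-one) | CC(C)(C)[Si](C)(C)OC/C=C(\C)C[C@H](O[Si](CC)(CC)CC)/C=C(CO[Si](c1ccccc1)(c1ccccc1)C(C)(C)C)\C[C@@H]1OC(C)(C)OC1=O | intermediate
12 | (2S,6S)-6-hydroxy C7 N-methoxy-N-methylamide | CC(C)(C)[Si](C)(C)OC/C=C(\C)C[C@H](O[Si](CC)(CC)CC)/C=C(CO[Si](c1ccccc1)(c1ccccc1)C(C)(C)C)\C[C@H](O)C(=O)N(C)OC | intermediate
13 | (2S,6S)-6-O-angeloyl C7 N-methoxy-N-methylamide | CC(C)(C)[Si](C)(C)OC/C=C(\C)C[C@H](O[Si](CC)(CC)CC)/C=C(CO[Si](c1ccccc1)(c1ccccc1)C(C)(C)C)\C[C@H](OC(=O)/C(C)=C\C)C(=O)N(C)OC | intermediate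
14 | methyl 3-hydroxypropanoate | COC(=O)CCO | starting material
15 | methyl 3-(triethylsilyloxy)propanoate | COC(=O)CCO[Si](CC)(CC)CC | intermediate
16 | (2S,6S)-β-keto ester (C7 ketone, C11 epimers, 13-OTES) | CC(C)(C)[Si](C)(C)OC/C=C(\C)C[C@H](O[Si](CC)(CC)CC)/C=C(CO[Si](c1ccccc1)(c1ccccc1)C(C)(C)C)\C[C@H](OC(=O)/C(C)=C\C)C(=O)C(CO[Si](CC)(CC)CC)C(=O)OC | intermediate
17 | (2S,6S,7Z)-enol triflate (2-OTES, 13-OTES, 8-OTBS, 15-OTBDPS, 6-OAng) | C/C=C(/C)C(=O)O[C@H](/C(OS(=O)(=O)C(F)(F)F)=C(\CO[Si](CC)(CC)CC)C(=O)OC)C/C(CO[Si](c1ccccc1)(c1ccccc1)C(C)(C)C)=C\[C@@H](O[Si](CC)(CC)CC)C/C(C)=C/CO[Si](C)(C)C(C)(C)C | intermediate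
18 | (2S,6S,7Z)-enol triflate 2,13-diol | C/C=C(/C)C(=O)O[C@H](/C(OS(=O)(=O)C(F)(F)F)=C(\CO)C(=O)OC)C/C(CO[Si](c1ccccc1)(c1ccccc1)C(C)(C)C)=C\[C@@H](O)C/C(C)=C/CO[Si](C)(C)C(C)(C)C | intermediate
19 | (2S,6S,7Z)-enol triflate 2,13-diacetate (8-OTBS) | C/C=C(/C)C(=O)O[C@H](/C(OS(=O)(=O)C(F)(F)F)=C(\COC(C)=O)C(=O)OC)C/C(CO[Si](c1ccccc1)(c1ccccc1)C(C)(C)C)=C\[C@@H](OC(C)=O)C/C(C)=C/CO[Si](C)(C)C(C)(C)C | intermediate
20 | (2S,6S,7Z,9E)-C8 allylic alcohol | C/C=C(/C)C(=O)O[C@H](/C(OS(=O)(=O)C(F)(F)F)=C(\COC(C)=O)C(=O)OC)C/C(CO[Si](c1ccccc1)(c1ccccc1)C(C)(C)C)=C\[C@@H](OC(C)=O)C/C(C)=C/CO | intermediate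
21 | (2S,6S,9R,10R)-epoxy alcohol | C/C=C(/C)C(=O)O[C@H](/C(OS(=O)(=O)C(F)(F)F)=C(\COC(C)=O)C(=O)OC)C/C(CO[Si](c1ccccc1)(c1ccccc1)C(C)(C)C)=C\[C@@H](OC(C)=O)C[C@@]1(C)O[C@@H]1CO | intermediate
22 | (2S,6S,9S,10R)-epoxy aldehyde (same spatial arrangement as 21) | C/C=C(/C)C(=O)O[C@H](/C(OS(=O)(=O)C(F)(F)F)=C(\COC(C)=O)C(=O)OC)C/C(CO[Si](c1ccccc1)(c1ccccc1)C(C)(C)C)=C\[C@@H](OC(C)=O)C[C@@]1(C)O[C@@H]1C=O | intermediate
23 | ring-closed γ-hydroxy enoate, formed as its chromium alkoxide (ten-membered ring, C8 epimers) | C/C=C(/C)C(=O)O[C@H]1C/C(CO[Si](c2ccccc2)(c2ccccc2)C(C)(C)C)=C\[C@@H](OC(C)=O)C[C@@]2(C)O[C@@H]2C(O)/C1=C(/COC(C)=O)C(=O)OC | intermediate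
24 | macrocyclic 8,12-butenolide with 9,10-epoxide (2S,6S,9R,10R; C8 epimers) | C/C=C(/C)C(=O)O[C@H]1C/C(CO[Si](c2ccccc2)(c2ccccc2)C(C)(C)C)=C\[C@@H](OC(C)=O)C[C@@]2(C)O[C@@H]2C3OC(=O)C(COC(C)=O)=C13 | intermediate
25 | 15-O-TBDPS ether of the target (2S,6S,10R) | C/C=C(/C)C(=O)O[C@H]1C/C(CO[Si](c2ccccc2)(c2ccccc2)C(C)(C)C)=C\[C@@H](OC(C)=O)C[C@@](C)(O)/C=C2/OC(=O)C(COC(C)=O)=C21 | intermediate
26 | CNP0165707.1 (2S,6S,10R) | C/C=C(/C)C(=O)O[C@H]1C/C(CO)=C\[C@@H](OC(C)=O)C[C@@](C)(O)/C=C2/OC(=O)C(COC(C)=O)=C21 | target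

Total step count: 20. Longest linear sequence: 17 steps (1, 3, 4, 5, 7, 8, 9, 11–20).

Steps most likely to fail

Step 18. The ten-membered closure may lose to oligomerisation, or divalent chromium may reductively open the α,β-epoxy aldehyde before the alkenylchromium adds. The fallback sets out from 20 and installs the epoxide after ring closure. MnO2 oxidation in CH2Cl2 gives the enal F1. The same CrCl2/NiCl2 closure on this epoxide-free aldehyde, followed by lactonisation, gives the 9,10-ene butenolide F2. Shi epoxidation of the trisubstituted C9=C10 olefin (D-fructose-derived ketone, KHSO5, buffered MeCN/water, 0 °C) should then give the (9R,10R)-epoxide, so the route is rejoined at 24.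

Step 19. The dienolate may expel the C13 acetate (vinylogous β-elimination) faster than it opens the epoxide, or the epoxide may open from a conformer that gives the ring-trans ylidene geometry. The fallback sets out from 24 and avoids a free dienolate. TESOTf and Et3N in CH2Cl2 (−78 to 0 °C) should convert the butenolide into its 2-silyloxyfuran and promote silyl-triflate-assisted vinylogous opening of the epoxide, giving the C10 triethylsilyl ether F3. The HF·pyridine conditions of step 20 then remove both silyl groups, so the route is rejoined at 26.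

Step 7. The hindered alkenyl iodide may undergo proto-deiodination or homocoupling instead of capturing the alkyl radical. The fallback sets out from 8 and uses polar chemistry. Iodine–lithium exchange (t-BuLi, Et2O, −78 °C), immediate transmetalation with MgBr2·OEt2 and CuI-catalysed opening of methyl (S)-glycidate at its CH2 terminus (THF, −40 °C) should give the α-hydroxy methyl ester F4. Amidation with MeNHOMe·HCl and iPrMgCl then rejoins the route at 12.

Further compounds
F1 | step 18 | (2S,6S,7Z,9E)-enal (C8 aldehyde conjugated with C9=C10, C7 enol triflate) | C/C=C(/C)C(=O)O[C@H](/C(OS(=O)(=O)C(F)(F)F)=C(\COC(C)=O)C(=O)OC)C/C(CO[Si](c1ccccc1)(c1ccccc1)C(C)(C)C)=C\[C@@H](OC(C)=O)C/C(C)=C/C=O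
F2 | step 18 | macrocyclic 8,12-butenolide with 9E olefin (2S,6S; C8 epimers) | C/C=C(/C)C(=O)O[C@H]1C/C(CO[Si](c2ccccc2)(c2ccccc2)C(C)(C)C)=C\[C@@H](OC(C)=O)C/C(C)=C/C2OC(=O)C(COC(C)=O)=C12
F3 | step 19 | 10-O-triethylsilyl 15-O-TBDPS ether of the target | C/C=C(/C)C(=O)O[C@H]1C/C(CO[Si](c2ccccc2)(c2ccccc2)C(C)(C)C)=C\[C@@H](OC(C)=O)C[C@@](C)(O[Si](CC)(CC)CC)/C=C2/OC(=O)C(COC(C)=O)=C21
F4 | step 7 | (2S,6S)-6-hydroxy C7 methyl ester (8-OTBS, 2-OTES, 15-OTBDPS) | CC(C)(C)[Si](C)(C)OC/C=C(\C)C[C@H](O[Si](CC)(CC)CC)/C=C(CO[Si](c1ccccc1)(c1ccccc1)C(C)(C)C)\C[C@H](O)C(=O)OC
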